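**Retrosynthetic overview**
1. Chiral pool: ricinoleic acid 1 supplies the whole C17 side chain (its C2–C18), the Z-alkene and the carbinol carbon. The carbinol has the (R)-configuration, and C1 of the acid is lost as CO2.
2. Benzylic C(sp3)–C(sp2) disconnection: 1 is activated with N-hydroxyphthalimide 2 as redox-active ester 3. Ester 3 is coupled decarboxylatively with 5-iodoresorcinol 4 to give the (R)-carbinol 5, without protecting groups.
3. Key disconnection C11'–O: 5 is inverted by SN2 carbon–oxygen bond formation. 2-(Azidomethyl)benzoic acid 6 is the self-cleaving oxygen donor, esters 7 and 8 stay in the flask, and the product is the (S)-carbinol 9.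
4. Rings: none is built. The benzene ring is bought with 4.

Assumption: side-chain locants (C1' to C17') count from the ring, and commercial ricinoleic acid is taken as the single (9Z,12R) isomer.

**Step 1**
Reactants: 1 ricinoleic acid, (9Z,12R)-12-hydroxyoctadec-9-enoic acid; 2 N-hydroxyphthalimide
Product: 3 1,3-dioxoisoindolin-2-yl (9Z,12R)-12-hydroxyoctadec-9-enoate
Conditions: 2 (1.05 equiv), DIC (1.05 equiv), DMAP (5 mol %), CH2Cl2, 0 °C to rt, 3 h; filter, short silica plug
Reagents that add atoms: none
Why: Steglich-type carbodiimide esterification, in which the O-acylisourea from 1 and DIC is intercepted by the acidic, strongly nucleophilic N–OH of 2 much faster than by the hindered secondary hydroxyl, so the redox-active ester forms without masking C12–OH and neither the Z-alkene nor the stereocentre is touched.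

**Step 2**
Reactants: 3 1,3-dioxoisoindolin-2-yl (9Z,12R)-12-hydroxyoctadec-9-enoate; 4 5-iodobenzene-1,3-diol (5-iodoresorcinol)
Product: 5 5-[(8Z,11R)-11-hydroxyheptadec-8-en-1-yl]benzene-1,3-diol
Conditions: 3 (1.3 equiv), 4 (1.0 equiv), NiBr2(dme) (10 mol %, dme = 1,2-dimethoxyethane), 4,4'-di-tert-butyl-2,2'-bipyridine (10 mol %), Zn dust (2.5 equiv), DMA, rt, 16 h, argon; aq NH4Cl
Reagents that add atoms: none
Why: Nickel-catalysed reductive decarboxylative cross-electrophile coupling, in which zerovalent nickel inserts into the C–I bond of 4, single-electron reduction of 3 gives CO2, phthalimide anion and the primary C17 radical, and the arylnickel species captures this radical and reductively eliminates; no carbon nucleophile or strong base is present, so the three O–H groups, the remote Z-alkene and the untouched (R)-stereocentre survive.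

**Step 3**
Reactants: 5 5-[(8Z,11R)-11-hydroxyheptadec-8-en-1-yl]benzene-1,3-diol; 6 2-(azidomethyl)benzoic acid
Product: 9 5-[(8Z,11S)-11-hydroxyheptadec-8-en-1-yl]benzene-1,3-diol, via azido ester 7 (not isolated), via amino ester 8 (not isolated)
Conditions: PPh3 (1.5 equiv), DIAD (1.5 equiv), THF, 0 °C, 15 min; then 5 + 6 (1.6 equiv) in THF, 0 °C to rt, 4 h; then PBu3 (2.0 equiv), H2O (20 equiv), 40 °C, 6 h; one flask, argon
Reagents that add atoms: none
Why: Proposed new method: a Mitsunobu-type SN2 C–O bond formation in which acid 6 serves as a self-cleaving hydroxide surrogate, so that a secondary alcohol becomes its free enantiomeric alcohol in one flask under neutral conditions: the preformed PPh3–DIAD betaine is protonated only by 6 (pKa about 3.7 against about 9.4 for the resorcinol O–H, so carboxylate is the sole anion and aryloxyphosphonium adducts of the phenols are reversible dead ends), the aliphatic hydroxyl of 5 is bound to phosphorus as an alkoxyphosphonium ion and displaced from the rear by the carboxylate, which inverts C11' from R to S and gives 7; only after all activator is spent does PBu3 reduce the azide (Staudinger reduction) to amine 8, whose nitrogen closes a five-membered lactam on the neighbouring ester carbonyl, an attack at the acyl carbon that leaves the new C11'–O bond and its configuration untouched and releases 9, which can no longer re-enter the substitution and racemise; the closest known reaction types are the Mitsunobu esterification with inversion and the phosphine-triggered removal of 2-(azidomethyl)benzoyl protecting groups, which have not been merged into a hydroxyl inversion nor shown on an unprotected alkenylresorcinol.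

**Compound list**
1 | ricinoleic acid, (9Z,12R)-12-hydroxyoctadec-9-enoic acid | CCCCCC[C@@H](O)C/C=C\CCCCCCCC(=O)O | starting material
2 | N-hydroxyphthalimide | O=C1c2ccccc2C(=O)N1O | starting material
3 | 1,3-dioxoisoindolin-2-yl (9Z,12R)-12-hydroxyoctadec-9-enoate | CCCCCC[C@@H](O)C/C=C\CCCCCCCC(=O)ON1C(=O)c2ccccc2C1=O | intermediate
4 | 5-iodobenzene-1,3-diol (5-iodoresorcinol) | Oc1cc(O)cc(I)c1 | starting material
5 | 5-[(8Z,11R)-11-hydroxyheptadec-8-en-1-yl]benzene-1,3-diol | CCCCCC[C@@H](O)C/C=C\CCCCCCCc1cc(O)cc(O)c1 | intermediate
6 | 2-(azidomethyl)benzoic acid | OC(=O)c1ccccc1CN=[N+]=[N-] | starting material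
7 | azido ester, (7S,9Z)-17-(3,5-dihydroxyphenyl)heptadec-9-en-7-yl 2-(azidomethyl)benzoate | CCCCCC[C@H](OC(=O)c1ccccc1CN=[N+]=[N-])C/C=C\CCCCCCCc1cc(O)cc(O)c1 | intermediate
8 | amino ester, (7S,9Z)-17-(3,5-dihydroxyphenyl)heptadec-9-en-7-yl 2-(aminomethyl)benzoate | CCCCCC[C@H](OC(=O)c1ccccc1CN)C/C=C\CCCCCCCc1cc(O)cc(O)c1 | intermediate
9 | 5-[(8Z,11S)-11-hydroxyheptadec-8-en-1-yl]benzene-1,3-diol (CNP0134805.1) | CCCCCC[C@H](O)C/C=C\CCCCCCCc1cc(O)cc(O)c1 | target

**Total step count:** 3. **Longest linear sequence:** 3 steps, from 1.

**Steps most likely to fail, most risky first**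

**Step 3 (the proposed new step).**
- Risks:
  - E2 loss of the activated hydroxyl toward the conjugated 8,10-diene.
  - Some retention through homoallyl participation.
  - Etherification of a phenol.
  - Sluggish lactam closure, which would leave 8 in the mixture.
- Fallback: known chemistry; it sets out from 5 and comes back at 9. Inversion and ester cleavage are separated and no trigger group is used.
- Compound 5 is esterified under standard Mitsunobu conditions (4-nitrobenzoic acid, PPh3, DIAD, THF, 0 °C to rt). This gives the stable (7S,9Z)-17-(3,5-dihydroxyphenyl)heptadec-9-en-7-yl 4-nitrobenzoate F1.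
- The ester is isolated and freed from diene and from any ester of retained configuration by chromatography.
- It is then solvolysed with K2CO3 in MeOH under argon to 9.

**Step 2.**
- Risks:
  - Acylation of a free phenol by the active ester 3.
  - Hydrodeiodination or biaryl formation from 4.
  - Z/E drift caused by nickel hydride.
- Fallback: it sets out from 4 (with 3) and comes back at 5. The protecting-group-free plan is given up.
- Compound 4 is acetylated (Ac2O, pyridine, rt) to 5-iodo-1,3-phenylene diacetate F2. This iodide is more electron-poor and free of O–H groups.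
- Coupling of F2 with 3 under NiBr2(dme), 4,4'-di-tert-butyl-2,2'-bipyridine and Zn in DMA gives 5-[(8Z,11R)-11-hydroxyheptadec-8-en-1-yl]-1,3-phenylene diacetate F3.
- The two aryl acetates of F3 are removed with K2CO3 in MeOH under argon to return 5.

**Step 1.**
- Risks:
  - Self-acylation of the free C12 hydroxyl (estolide oligomers).
  - N-acylurea formation.
  - Loss of 3 on silica.
- Fallback: it sets out from 1 and comes back at 5. The carbinol is masked before the acid is activated.
- Compound 1 is acetylated (Ac2O, pyridine, then water to hydrolyse the mixed anhydride) to (9Z,12R)-12-acetoxyoctadec-9-enoic acid F4.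
- Condensation of F4 with 2 (DIC, DMAP, CH2Cl2) gives 1,3-dioxoisoindolin-2-yl (9Z,12R)-12-acetoxyoctadec-9-enoate F5.
- Nickel/zinc coupling of F5 with 4 as in step 2 gives (7R,9Z)-17-(3,5-dihydroxyphenyl)heptadec-9-en-7-yl acetate F6.
- Methanolysis of F6 (K2CO3, MeOH, argon) occurs at the acyl carbon, so the configuration is retained, and returns 5.

**Further compounds**
F1 | step 3 | (7S,9Z)-17-(3,5-dihydroxyphenyl)heptadec-9-en-7-yl 4-nitrobenzoate | CCCCCC[C@H](OC(=O)c1ccc(cc1)[N+](=O)[O-])C/C=C\CCCCCCCc1cc(O)cc(O)c1
F2 | step 2 | 5-iodo-1,3-phenylene diacetate | CC(=O)Oc1cc(I)cc(OC(C)=O)c1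
F3 | step 2 | 5-[(8Z,11R)-11-hydroxyheptadec-8-en-1-yl]-1,3-phenylene diacetate | CCCCCC[C@@H](O)C/C=C\CCCCCCCc1cc(OC(C)=O)cc(OC(C)=O)c1
F4 | step 1 | (9Z,12R)-12-acetoxyoctadec-9-enoic acid | CCCCCC[C@@H](OC(C)=O)C/C=C\CCCCCCCC(=O)O
F5 | step 1 | 1,3-dioxoisoindolin-2-yl (9Z,12R)-12-acetoxyoctadec-9-enoate | CCCCCC[C@@H](OC(C)=O)C/C=C\CCCCCCCC(=O)ON1C(=O)c2ccccc2C1=O
F6 | step 1 | (7R,9Z)-17-(3,5-dihydroxyphenyl)heptadec-9-en-7-yl acetate | CCCCCC[C@@H](OC(C)=O)C/C=C\CCCCCCCc1cc(O)cc(O)c1
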